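**Plan**

Atom labels: ring A is the methoxy ring (C1 butyryl, C2 methyl, C3 bridging CH2, C4 OMe, C5 methyl, C6 OH); ring B is the trihydroxy ring (C1' bridge, C2' OH, C3' methyl, C4' OH, C5' butyryl, C6' OH).
Retrosynthesis: the C5'–acyl bond is cut first (Friedel–Crafts). Ring B is then opened at C3'–C4', C1'–C2' and C4'–C5' into 1-siloxypropyne and a 3-isopropoxycyclobutenone whose C2 carries the ring A methylene. The cyclobutenone is cut into ketene and an alkynyl ether, and that ether at its benzyl–alkynyl bond.
Forward: 2,5-dimethylresorcinol is elaborated into ring A (butyryl, O-methyl, formyl to bromomethyl, O-benzyl). The bromide is extended by an isopropoxyethynyl unit, ketene closes the four-membered ring, the benzannulation grows ring B from it, and C5' butyrylation plus two deprotections finish.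
Enabling feature: ring B has oxygen on C2', C4' and C6', with the C3' methyl between C2' and C4' and the bridge carbon C1' between C2' and C6'. This is the pattern obtained when 1-siloxypropyne (C2'–O, C3'–methyl) is inserted between the carbonyl carbon (C4') and C2 (C1') of a 3-alkoxycyclobutenone (C3 becomes C6', CH2 becomes C5').
Stereochemistry: the target is achiral and no stereocentre has to be set; regiochemistry comes from the polarisation of the siloxyalkyne and from each aromatic substitution meeting a single free ring carbon.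

Key step: step 11

Remark: the enol-ether oxygen of the cyclobutenone is carried as isopropyl, not ethyl, because once C5' is acylated the carbonyl is chelated by the C4' hydroxyl and a primary ether on C6' could not be removed without losing the ring A methyl ether; ketene gas is taken from a laboratory generator (pyrolysis of acetone).

**Route**

Step 1
Reactants: 1 2,5-dimethylbenzene-1,3-diol (2,5-dimethylresorcinol); 2 butanoyl chloride
Product: 3 1-(2,4-dihydroxy-3,6-dimethylphenyl)butan-1-one
Conditions: AlCl3, PhNO2, 0 to 50 °C; aq. HCl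
Reagents that add atoms: none
Why: Friedel–Crafts acylation can only enter one of the two equivalent free ring carbons (each ortho to one hydroxyl and para to the other), and the new acyl group deactivates the ring against a second acylation.

Step 2
Reactants: 3 1-(2,4-dihydroxy-3,6-dimethylphenyl)butan-1-one
Product: 4 1-(2-hydroxy-4-methoxy-3,6-dimethylphenyl)butan-1-one
Conditions: MeI (1.1 equiv), K2CO3 (1.1 equiv), acetone, reflux
Reagents that add atoms: iodomethane, CI
Why: Williamson etherification with one equivalent of base should methylate only the 4-hydroxyl, because the 2-hydroxyl is hydrogen-bonded to the ketone and much less nucleophilic, the usual selectivity of 2,4-dihydroxyaryl ketones.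

Step 3
Reactants: 4 1-(2-hydroxy-4-methoxy-3,6-dimethylphenyl)butan-1-one
Product: 6 3-butanoyl-4-hydroxy-6-methoxy-2,5-dimethylbenzaldehyde, via alpha-chloro ether 5 (not isolated)
Conditions: Cl2CHOMe, TiCl4, CH2Cl2, −20 to 0 °C; H2O
Reagents that add atoms: dichloromethyl methyl ether, COC(Cl)Cl; water, O
Why: Rieche formylation (electrophilic aromatic substitution) has a single unsubstituted ring carbon to attack, para to the free hydroxyl and ortho to the methoxyl, and hydrolysis of alpha-chloro ether 5 on work-up releases the aldehyde.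

Step 4
Reactants: 6 3-butanoyl-4-hydroxy-6-methoxy-2,5-dimethylbenzaldehyde
Product: 7 4-(benzyloxy)-3-butanoyl-6-methoxy-2,5-dimethylbenzaldehyde
Conditions: BnBr, K2CO3, DMF, 60 °C
Reagents that add atoms: benzyl bromide, BrCc1ccccc1
Why: Williamson O-benzylation of the phenol, made acidic by the para formyl and ortho acyl groups, masks a hydroxyl that would otherwise open a quinone methide pathway once the para carbon carries a bromomethyl group.

Step 5
Reactants: 7 4-(benzyloxy)-3-butanoyl-6-methoxy-2,5-dimethylbenzaldehyde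
Product: 8 1-[2-(benzyloxy)-5-(hydroxymethyl)-4-methoxy-3,6-dimethylphenyl]butan-1-one
Conditions: NaBH4, MeOH–THF, −20 °C
Reagents that add atoms: none
Why: Chemoselective hydride reduction should take the aldehyde only, since the aryl ketone is flanked by two ortho substituents and reacts far more slowly with NaBH4 at low temperature.

Step 6
Reactants: 8 1-[2-(benzyloxy)-5-(hydroxymethyl)-4-methoxy-3,6-dimethylphenyl]butan-1-one
Product: 9 1-[2-(benzyloxy)-5-(bromomethyl)-4-methoxy-3,6-dimethylphenyl]butan-1-one
Conditions: CBr4, PPh3, CH2Cl2, 0 °C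
Reagents that add atoms: carbon tetrabromide, BrC(Br)(Br)Br
Why: The Appel reaction converts the primary benzylic alcohol into the bromide under neutral conditions that leave the ketone and both ethers untouched.

Step 7
Reactants: 10 trichloroethene; 11 propan-2-ol
Product: 13 (E)-1,2-dichloro-1-(propan-2-yloxy)ethene, via potassium propan-2-olate 12 (not isolated)
Conditions: KH, THF, 0 °C; then 10, rt
Reagents that add atoms: none
Why: Addition–elimination of an alkoxide on trichloroethene (anti addition to dichloroacetylene formed in situ) is the standard entry to 1,2-dichlorovinyl ethers, which serve as precursors of alkoxyacetylides.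

Step 8
Reactants: 9 1-[2-(benzyloxy)-5-(bromomethyl)-4-methoxy-3,6-dimethylphenyl]butan-1-one; 13 (E)-1,2-dichloro-1-(propan-2-yloxy)ethene
Product: 16 1-{2-(benzyloxy)-4-methoxy-3,6-dimethyl-5-[3-(propan-2-yloxy)prop-2-yn-1-yl]phenyl}butan-1-one, via lithium alkoxyacetylide 14 (not isolated), via alkynylzinc chloride 15 (not isolated)
Conditions: 13, n-BuLi (2 equiv), THF, −78 °C; ZnCl2, −78 to 0 °C; then 9, PdCl2(DPEphos) (3 mol %), rt
Reagents that add atoms: none
Why: Two equivalents of n-BuLi turn the dichlorovinyl ether into the lithium alkoxyacetylide (elimination, then chlorine–lithium exchange), and after transmetalation to zinc a Negishi benzyl–alkynyl cross-coupling joins it to the bromide, the zinc acetylide being too mild to add to or enolise the ring A ketone (DPEphos is bis[2-(diphenylphosphino)phenyl] ether).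

Step 9
Reactants: 16 1-{2-(benzyloxy)-4-methoxy-3,6-dimethyl-5-[3-(propan-2-yloxy)prop-2-yn-1-yl]phenyl}butan-1-one
Product: 17 2-{[4-(benzyloxy)-3-butanoyl-6-methoxy-2,5-dimethylphenyl]methyl}-3-(propan-2-yloxy)cyclobut-2-en-1-one
Conditions: ketene (gas stream, freshly generated by pyrolysis of acetone), CH2Cl2, 0 °C to rt
Reagents that add atoms: ketene, C=C=O
Why: The [2+2] cycloaddition of ketene with a 1-alkoxyalkyne is the classical route to 3-alkoxycyclobutenones, and because the nucleophilic benzyl-bearing alkyne carbon bonds to the ketene carbonyl carbon the benzyl group ends on C2 and the alkoxy group on C3.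

Step 10
Reactants: 18 ethyl acetate
Product: 22 triisopropyl(prop-1-yn-1-yloxy)silane, via tetrahedral adduct 19 (not isolated), via dibromo enolate 20 (not isolated), via lithium propynolate 21 (not isolated)
Conditions: CH2Br2, LiTMP (lithium 2,2,6,6-tetramethylpiperidide), THF, −78 °C; LiN(SiMe3)2; n-BuLi, −78 °C to rt; TIPSCl, −78 °C to rt
Reagents that add atoms: dibromomethane, BrCBr; chlorotriisopropylsilane, CC(C)[Si](Cl)(C(C)C)C(C)C
Why: This is the Kowalski ester homologation stopped at the ynolate: dibromomethyllithium adds to the ester, enolisation and bromine–lithium exchange trigger the carbenoid 1,2-shift to lithium propynolate, and the bulky silyl chloride caps it on oxygen.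

Step 11
Reactants: 17 2-{[4-(benzyloxy)-3-butanoyl-6-methoxy-2,5-dimethylphenyl]methyl}-3-(propan-2-yloxy)cyclobut-2-en-1-one; 22 triisopropyl(prop-1-yn-1-yloxy)silane
Product: 27 1-[2-(benzyloxy)-5-{[4-hydroxy-3-methyl-6-(propan-2-yloxy)-2-(triisopropylsilyloxy)phenyl]methyl}-4-methoxy-3,6-dimethylphenyl]butan-1-one, via vinylketene 23 (not isolated), via vinylcyclobutenone 24 (not isolated), via dienylketene 25 (not isolated), via cyclohexadienone 26 (not isolated)
Conditions: 22 (3 equiv), toluene, sealed tube, 110–140 °C
Reagents that add atoms: none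
Why: Proposed new method: heating should open 17 by 4-pi electrocyclic cleavage of its C(=O)–CH2 bond to vinylketene 23, whose ketene C=C adds the siloxyalkyne in a [2+2] cycloaddition (forming C3'–C4' and C1'–C2') to give 4-vinylcyclobutenone 24; a second 4-pi opening gives dienylketene 25, which closes the six-membered ring B by thermal disrotatory 6-pi electrocyclisation (ketene carbon to terminal CH2, re-forming C4'–C5'), and cyclohexa-2,4-dienone 26 tautomerises to the C4' phenol. The closest known reaction type is the Danheiser benzannulation of 3-alkyl- and 3-arylcyclobutenones with siloxyalkynes; what is new is the 3-alkoxy group on the starting cyclobutenone. It is expected to open because squarate-derived 3-alkoxycyclobutenones open thermally in their ring expansions and because intermediate 24 of every such benzannulation is itself a 3-siloxycyclobutenone that opens under the reaction conditions. No stereocentre remains, since the quaternary carbon of 24 is lost on ring opening. The selectivity needed is the orientation of the [2+2] step, secured by the polarisation of 22: its nucleophilic methyl-bearing carbon bonds to the electrophilic ketene carbonyl carbon and its siloxy carbon to the ketene alpha carbon, so the methyl lands on C3' between two oxygens and the ring A methylene on C1'. An excess of 22 should keep 23 from dimerising or acylating the product phenol, and the ring A ketone, benzyl ether and methyl ether are inert to neutral heating.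

Step 12
Reactants: 27 1-[2-(benzyloxy)-5-{[4-hydroxy-3-methyl-6-(propan-2-yloxy)-2-(triisopropylsilyloxy)phenyl]methyl}-4-methoxy-3,6-dimethylphenyl]butan-1-one; 2 butanoyl chloride
Product: 28 1-[3-{[4-(benzyloxy)-3-butanoyl-6-methoxy-2,5-dimethylphenyl]methyl}-6-hydroxy-5-methyl-2-(propan-2-yloxy)-4-(triisopropylsilyloxy)phenyl]butan-1-one
Conditions: TiCl4, CH2Cl2, −40 to 0 °C; aq. HCl
Reagents that add atoms: none
Why: Friedel–Crafts acylation, directed by the titanium phenoxide of the C4' hydroxyl, should enter C5', the only unsubstituted aromatic carbon in the molecule, which is activated by three oxygen substituents (ortho, ortho and para).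

Step 13
Reactants: 28 1-[3-{[4-(benzyloxy)-3-butanoyl-6-methoxy-2,5-dimethylphenyl]methyl}-6-hydroxy-5-methyl-2-(propan-2-yloxy)-4-(triisopropylsilyloxy)phenyl]butan-1-one
Product: 29 1-[3-{[4-(benzyloxy)-3-butanoyl-6-methoxy-2,5-dimethylphenyl]methyl}-4,6-dihydroxy-5-methyl-2-(propan-2-yloxy)phenyl]butan-1-one
Conditions: Bu4NF, AcOH, THF, 0 °C
Reagents that add atoms: none
Why: Fluoride-mediated desilylation should be fast for an aryl silyl ether para to a ketone, acetic acid buffers the phenoxide, and with ring A still benzylated the bridge cannot fragment through a quinone methide.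

Step 14
Reactants: 29 1-[3-{[4-(benzyloxy)-3-butanoyl-6-methoxy-2,5-dimethylphenyl]methyl}-4,6-dihydroxy-5-methyl-2-(propan-2-yloxy)phenyl]butan-1-one
Product: 30 1-[3-{[3-butanoyl-4-hydroxy-6-methoxy-2,5-dimethylphenyl]methyl}-2,4,6-trihydroxy-5-methylphenyl]butan-1-one (CNP0189103.0)
Conditions: BCl3, C6HMe5, CH2Cl2, −78 to 0 °C; MeOH, then H2O
Reagents that add atoms: none
Why: Lewis-acid ether cleavage with BCl3 removes benzyl (cation trapped by pentamethylbenzene) and secondary isopropyl ethers at or below 0 °C, conditions under which an aryl methyl ether that is not ortho to a carbonyl should persist.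

**Compound list**

1 | 2,5-dimethylbenzene-1,3-diol (2,5-dimethylresorcinol) | Cc1cc(O)c(C)c(O)c1 | starting material
2 | butanoyl chloride | CCCC(=O)Cl | starting material
3 | 1-(2,4-dihydroxy-3,6-dimethylphenyl)butan-1-one | CCCC(=O)c1c(C)cc(O)c(C)c1O | intermediate
4 | 1-(2-hydroxy-4-methoxy-3,6-dimethylphenyl)butan-1-one | CCCC(=O)c1c(C)cc(OC)c(C)c1O | intermediate
5 | 1-{3-[chloro(methoxy)methyl]-6-hydroxy-4-methoxy-2,5-dimethylphenyl}butan-1-one (racemic, formed in the flask) | CCCC(=O)c1c(C)c(C(Cl)OC)c(OC)c(C)c1O | intermediate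
6 | 3-butanoyl-4-hydroxy-6-methoxy-2,5-dimethylbenzaldehyde | CCCC(=O)c1c(C)c(C=O)c(OC)c(C)c1O | intermediate
7 | 4-(benzyloxy)-3-butanoyl-6-methoxy-2,5-dimethylbenzaldehyde | CCCC(=O)c1c(C)c(C=O)c(OC)c(C)c1OCc2ccccc2 | intermediate
8 | 1-[2-(benzyloxy)-5-(hydroxymethyl)-4-methoxy-3,6-dimethylphenyl]butan-1-one | CCCC(=O)c1c(C)c(CO)c(OC)c(C)c1OCc2ccccc2 | intermediate
9 | 1-[2-(benzyloxy)-5-(bromomethyl)-4-methoxy-3,6-dimethylphenyl]butan-1-one | CCCC(=O)c1c(C)c(CBr)c(OC)c(C)c1OCc2ccccc2 | intermediate
10 | trichloroethene | ClC=C(Cl)Cl | starting material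
11 | propan-2-ol | CC(C)O | starting material
12 | potassium propan-2-olate (formed in the flask) | CC(C)[O-].[K+] | intermediate
13 | (E)-1,2-dichloro-1-(propan-2-yloxy)ethene | CC(C)O/C(Cl)=C\Cl | intermediate
14 | lithium (propan-2-yloxy)ethynide (formed in the flask) | [Li]C#COC(C)C | intermediate
15 | chloro[(propan-2-yloxy)ethynyl]zinc (formed in the flask) | Cl[Zn]C#COC(C)C | intermediate
16 | 1-{2-(benzyloxy)-4-methoxy-3,6-dimethyl-5-[3-(propan-2-yloxy)prop-2-yn-1-yl]phenyl}butan-1-one | CCCC(=O)c1c(C)c(CC#COC(C)C)c(OC)c(C)c1OCc2ccccc2 | intermediate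
17 | 2-{[4-(benzyloxy)-3-butanoyl-6-methoxy-2,5-dimethylphenyl]methyl}-3-(propan-2-yloxy)cyclobut-2-en-1-one | CC(C)OC1=C(Cc2c(C)c(C(=O)CCC)c(OCc3ccccc3)c(C)c2OC)C(=O)C1 | intermediate
18 | ethyl acetate | CCOC(C)=O | starting material
19 | lithium 1,1-dibromo-2-ethoxypropan-2-olate (racemic, formed in the flask) | CCOC(C)(O[Li])C(Br)Br | intermediate
20 | lithium 1,1-dibromoprop-1-en-2-olate (formed in the flask) | CC(O[Li])=C(Br)Br | intermediate
21 | lithium prop-1-yn-1-olate (formed in the flask) | CC#CO[Li] | intermediate
22 | triisopropyl(prop-1-yn-1-yloxy)silane | CC#CO[Si](C(C)C)(C(C)C)C(C)C | intermediate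
23 | 2-{[4-(benzyloxy)-3-butanoyl-6-methoxy-2,5-dimethylphenyl]methyl}-3-(propan-2-yloxy)buta-1,3-dien-1-one (vinylketene, formed in the flask) | C=C(OC(C)C)C(Cc1c(C)c(C(=O)CCC)c(OCc2ccccc2)c(C)c1OC)=C=O | intermediate
24 | 4-{[4-(benzyloxy)-3-butanoyl-6-methoxy-2,5-dimethylphenyl]methyl}-2-methyl-4-[1-(propan-2-yloxy)ethenyl]-3-(triisopropylsilyloxy)cyclobut-2-en-1-one (racemic, formed in the flask) | CC1=C(O[Si](C(C)C)(C(C)C)C(C)C)C(Cc2c(C)c(C(=O)CCC)c(OCc3ccccc3)c(C)c2OC)(C(=C)OC(C)C)C1=O | intermediate
25 | 4-{[4-(benzyloxy)-3-butanoyl-6-methoxy-2,5-dimethylphenyl]methyl}-2-methyl-5-(propan-2-yloxy)-3-(triisopropylsilyloxy)hexa-1,3,5-trien-1-one, ketene arm cis to enol ether arm about C3=C4 (dienylketene, formed in the flask) | O=C=C(C)/C(O[Si](C(C)C)(C(C)C)C(C)C)=C(\C(=C)OC(C)C)Cc1c(C)c(C(=O)CCC)c(OCc2ccccc2)c(C)c1OC | intermediate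
26 | 4-{[4-(benzyloxy)-3-butanoyl-6-methoxy-2,5-dimethylphenyl]methyl}-2-methyl-5-(propan-2-yloxy)-3-(triisopropylsilyloxy)cyclohexa-2,4-dien-1-one (formed in the flask) | CC1=C(O[Si](C(C)C)(C(C)C)C(C)C)C(Cc2c(C)c(C(=O)CCC)c(OCc3ccccc3)c(C)c2OC)=C(OC(C)C)CC1=O | intermediate
27 | 1-[2-(benzyloxy)-5-{[4-hydroxy-3-methyl-6-(propan-2-yloxy)-2-(triisopropylsilyloxy)phenyl]methyl}-4-methoxy-3,6-dimethylphenyl]butan-1-one | CC(C)Oc1cc(O)c(C)c(O[Si](C(C)C)(C(C)C)C(C)C)c1Cc1c(C)c(C(=O)CCC)c(OCc2ccccc2)c(C)c1OC | intermediate
28 | 1-[3-{[4-(benzyloxy)-3-butanoyl-6-methoxy-2,5-dimethylphenyl]methyl}-6-hydroxy-5-methyl-2-(propan-2-yloxy)-4-(triisopropylsilyloxy)phenyl]butan-1-one | CCCC(=O)c1c(O)c(C)c(O[Si](C(C)C)(C(C)C)C(C)C)c(Cc2c(C)c(C(=O)CCC)c(OCc3ccccc3)c(C)c2OC)c1OC(C)C | intermediate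
29 | 1-[3-{[4-(benzyloxy)-3-butanoyl-6-methoxy-2,5-dimethylphenyl]methyl}-4,6-dihydroxy-5-methyl-2-(propan-2-yloxy)phenyl]butan-1-one | CCCC(=O)c1c(O)c(C)c(O)c(Cc2c(C)c(C(=O)CCC)c(OCc3ccccc3)c(C)c2OC)c1OC(C)C | intermediate
30 | 1-[3-{[3-butanoyl-4-hydroxy-6-methoxy-2,5-dimethylphenyl]methyl}-2,4,6-trihydroxy-5-methylphenyl]butan-1-one (CNP0189103.0, achiral) | CCCC(=O)c1c(C)c(Cc2c(O)c(C)c(O)c(C(=O)CCC)c2O)c(OC)c(C)c1O | target

**Step count and risks**

Total step count: 14. Longest linear sequence: 12 (steps 1–6, 8, 9, 11–14); steps 7 and 10 are one-step branches.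

Steps most likely to fail:

1. Step 11 (proposed new method). The vinylogous-ester stabilisation of the 3-alkoxycyclobutenone may keep the four-membered ring closed up to temperatures at which the siloxyalkyne degrades. Alternatively, the alkoxy vinylketene may be lost to dimerisation or to acylation of the phenol it produces before the alkyne intercepts it. The fallback uses known chemistry, sets out from alcohol 8 and comes back at target 30. Commercial 2-methylbenzene-1,3,5-triol would be C-acylated with 2 (AlCl3, PhNO2) to 1-(2,4,6-trihydroxy-3-methylphenyl)butan-1-one F1. Acid-catalysed Friedel–Crafts benzylation of F1 with 8 (TsOH cat., dioxane, rt) at its single free ring carbon should give 1-[3-{[4-(benzyloxy)-3-butanoyl-6-methoxy-2,5-dimethylphenyl]methyl}-2,4,6-trihydroxy-5-methylphenyl]butan-1-one F2; self-condensation of 8 is excluded because ring A has no free position. Hydrogenolysis of F2 (H2, 10% Pd/C, EtOAc) would then give 30.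

2. Step 8. Transfer of the alkoxyethynyl group from zinc may be slow, so that homocoupling of the benzylic bromide or base-induced isomerisation of the benzylic alkyne to an allenyl ether takes over; the ynol ether may also hydrate during isolation. The fallback sets out from 14 (generated from 13 as in step 8) and 9 and comes back at 16. Acetylide 14 would be quenched with Bu3SnCl to the distillable tributyl[(propan-2-yloxy)ethynyl]stannane F3. This would be coupled with 9 in a Stille reaction (Pd(PPh3)4, THF, 50 °C), so that the benzyl–alkynyl bond forms from a purified, neutral alkynyl donor with no organolithium or zinc salt present.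

3. Step 12. The acyl chloride may acylate the C4' oxygen instead of C5', and TiCl4 may strip the benzyl, isopropyl or silyl ether and then promote acid cleavage of the electron-rich diarylmethane bond. The fallback sets out from 27 and comes back at 28. A Houben–Hoesch reaction (butyronitrile, ZnCl2, HCl gas, Et2O, 0 °C) should deposit the ketiminium chloride of 28, 1-[3-{[4-(benzyloxy)-3-butanoyl-6-methoxy-2,5-dimethylphenyl]methyl}-6-hydroxy-5-methyl-2-(propan-2-yloxy)-4-(triisopropylsilyloxy)phenyl]butan-1-iminium chloride F4. Hydrolysis of F4 in warm water gives 28; the nitrilium electrophile acylates carbon only, and ZnCl2 is a far milder Lewis acid.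

**Further compounds**

F1 | step 11 | 1-(2,4,6-trihydroxy-3-methylphenyl)butan-1-one | CCCC(=O)c1c(O)c(C)c(O)cc1O
F2 | step 11 | 1-[3-{[4-(benzyloxy)-3-butanoyl-6-methoxy-2,5-dimethylphenyl]methyl}-2,4,6-trihydroxy-5-methylphenyl]butan-1-one | CCCC(=O)c1c(O)c(C)c(O)c(Cc2c(C)c(C(=O)CCC)c(OCc3ccccc3)c(C)c2OC)c1O
F3 | step 8 | tributyl[(propan-2-yloxy)ethynyl]stannane | CCCC[Sn](CCCC)(CCCC)C#COC(C)C
F4 | step 12 | 1-[3-{[4-(benzyloxy)-3-butanoyl-6-methoxy-2,5-dimethylphenyl]methyl}-6-hydroxy-5-methyl-2-(propan-2-yloxy)-4-(triisopropylsilyloxy)phenyl]butan-1-iminium chloride | CCCC(=[NH2+])c1c(O)c(C)c(O[Si](C(C)C)(C(C)C)C(C)C)c(Cc2c(C)c(C(=O)CCC)c(OCc3ccccc3)c(C)c2OC)c1OC(C)C.[Cl-]
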